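At 20 min the two earlier runs can be laid side by side, and in the ratio of their readings time drops out. Zeta then reads 5% of left-handed product and gamma 18%, each with a scatter of 2 percentage points.

common to all: left-handed substrate 19 mM; right-handed substrate 19 mM; gas 0.66 mM (held)
- zeta: free catalyst 0.45 mol%; run made earlier
- gamma: free catalyst 6.8 mol%; run made earlier
- winter: free catalyst 0.6 mol%; time 20 min
- spring: free catalyst 5 mol%; time 20 min
- noon: free catalyst 0.4 mol%; time 20 min
- summer: free catalyst 1.3 mol%; time 20 min

| run | time / min | left-handed product / % |
|---|---|---|
| zeta | 3.00 | 0 |
| zeta | 6.00 | 0 |
| zeta | 8.00 | 2 |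
| zeta | 12.0 | 6 |
| zeta | 15.0 | 7 |
| zeta | 20.0 | 5 |
| gamma | 1.50 | 1 |
| gamma | 2.50 | 4 |
| gamma | 4.00 | 1 |
| gamma | 6.00 | 4 |
| gamma | 8.00 | 3 |
| gamma | 12.0 | 5 |
| gamma | 20.0 | 18 |

(standard deviation of a reading: 2 percentage points)

1. the flasks put in order of amount of left-handed product, in percent of the left-handed substrate and right-handed substrate together charged, best first, at 20 min (winter / spring / noon / summer)
2. the amount of left-handed product, in percent of the left-handed substrate and right-handed substrate together charged of the flask you put first, at 20 min
3. the amount of left-handed product, in percent of the left-handed substrate and right-handed substrate together charged of the flask you put last, at 20 min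

The bench rule says product goes with catalyst. Applied honestly to spring, it scales zeta by the loading ratio:

5% × 5 mol% / 0.45 mol% = 55.6%

That is more than the 50.0% of the charge that is left-handed substrate, so the rule cannot hold up there. But the runs part from the rule while still below that ceiling, with gamma at 18%: from zeta to gamma the loading rises by a factor of 15.1, the product by 3.60.

So we carry a different quantity, the loading exponent, the logarithm of the product ratio over the logarithm of the loading ratio at one time (the apparent order in free catalyst):

n = ln(18% / 5%) / ln(6.8 mol% / 0.45 mol%) = 0.472

It is a reading and carries their scatter. Our own reckoning scales each end from the nearer run: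

spring: 18% × (5 mol% / 6.8 mol%)^n = 15.6%

noon: 5% × (0.4 mol% / 0.45 mol%)^n = 4.73%

The forecast puts the flasks spring > summer > winter > noon, with 15% first (range 10% to 20%) and 5.5% last (range 3% to 8%), taking product “roughly as a 0.4 power of loading”. That power differs from our n and its two amounts differ from ours, but our order is the same.

The flasks stand spring > summer > winter > noon, with 19.0% in spring and 7.54% in noon.

    free catalyst + left-handed substrate ⇌ catalyst intermediate A (K = 50.0 /M, k = 2590 /M/min)
    free catalyst + right-handed substrate ⇌ catalyst intermediate B (K = 910 /M, k = 2160 /M/min)
    coupling partner + catalyst intermediate A → free catalyst + left-handed product (k = 34800 /M/min)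
    coupling partner + catalyst intermediate B → free catalyst + right-handed product (k = 15800 /M/min)
    gas ⇌ coupling partner, rate k5*(csat - [coupling partner]) (kL = 2.14 /min)

Beside its left-handed product, spring holds 45.6% of right-handed product. Now n goes to one further flask, like spring but with 1.2 mol% of free catalyst, twice the loading of winter. Scaling the 9.50% of winter gives 13.2%, and that flask holds 12.9%.

The readings are simulated for substances that don't exist; noise was put on by code.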